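**Retrosynthetic overview**

1. Locants: drimane-type numbering, primed for the right-hand bicycle (C-4' gem-dimethyl carbon, C-5' ring-fusion CH, C-10' ring-fusion C–CH3, C-8'=C-9' alkene); C-11/C-12 are the two linking CH2 groups.
2. Last disconnection: the sp3–sp2 bond C-12–C-9', giving the alkylzinc from iodide 20 (rings A/B taken intact from (+)-sclareolide) and alkenyl triflate 14; the triflate fixes the position of the tetrasubstituted C-8'=C-9' alkene.
3. Ring A' of the right half is opened at C-4'–C-5': bicyclic enone 12 comes from monocyclic dienone 10 by a hydrogen-atom-transfer-initiated 6-exo radical cyclisation that creates the cis ring fusion.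
4. Enabling feature: C-4' (a tertiary radical site) hangs three CH2 groups from quaternary C-10', and C-5' is the terminus of the ring-B' dienone C-5'=C-6'–C-7'=C-8'–C-9'=O. The tether can only deliver syn (cis fusion), and the activating carbonyl sits at C-9', where the triflate is needed.
5. Order of rings: A/B from the chiral pool; B' from 2,6-dimethylcyclohexanone, with C-10' set by Pd-catalysed decarboxylative asymmetric allylation; A' last, in the key step.

Key step: step 6

Remark: the (R)-PHOX ligand in step 2 is chosen by analogy with the parent 2-methylcyclohexanone substrate, where the (S)-ligand gives the (S)-ketone; the racemic methyl-bearing α-centre of 3 is assumed not to override catalyst control. The enantiomeric purity of 4 should be checked, because any minor enantiomer ends as a diastereomer of the target.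
Remark: 2,6-dimethylcyclohexanone, (+)-sclareolide and both enantiomers of t-Bu-PHOX are taken as commercially available.

**Route**

Step 1
Reactants: 1 2,6-dimethylcyclohexan-1-one
Product: 3 allyl 2,6-dimethylcyclohex-1-en-1-yl carbonate, via lithium enolate 2 (not isolated)
Conditions: LiHMDS, THF, 0 °C; then allyl chloroformate, −78 °C
Reagents that add atoms: allyl chloroformate, C=CCOC(=O)Cl
Why: The ketone can form only one (tetrasubstituted) enolate, and its O-acylation by the chloroformate (enol carbonate formation) gives the substrate for step 2; no stereocentre is set.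

Step 2
Reactants: 3 allyl 2,6-dimethylcyclohex-1-en-1-yl carbonate
Product: 4 (2R)-2-allyl-2,6-dimethylcyclohexan-1-one (both C-6 epimers)
Conditions: Pd2(dba)3 (2.5 mol%), (R)-t-Bu-PHOX (6 mol%), THF, 25 °C
Reagents that add atoms: none
Why: Decarboxylative asymmetric allylic alkylation (Tsuji allylation): loss of CO2 gives a chiral Pd-enolate/π-allyl pair whose C–C bond formation sets the quaternary centre (future C-10') as R under ligand control, while the C-6 methyl centre is irrelevant because it becomes sp2 in step 4.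

Step 3
Reactants: 4 (2R)-2-allyl-2,6-dimethylcyclohexan-1-one
Product: 6 (2R)-2,6-dimethyl-2-(4-methylpent-4-en-1-yl)cyclohexan-1-one, via B-alkyl-9-BBN adduct 5 (not isolated)
Conditions: 9-BBN, THF, 0 °C to rt; then 2-bromopropene, PdCl2(dppf) (3 mol%), aq NaOH, THF, 45 °C
Reagents that add atoms: 2-bromopropene, CC(Br)=C
Why: Anti-Markovnikov hydroboration should be chemoselective for the terminal alkene over the hindered ketone, and B-alkyl Suzuki–Miyaura coupling then installs the 1,1-disubstituted alkene that becomes C-4' with its two methyl groups; the quaternary centre is not touched.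

Step 4
Reactants: 6 (2R)-2,6-dimethyl-2-(4-methylpent-4-en-1-yl)cyclohexan-1-one
Product: 8 (6S)-2,6-dimethyl-6-(4-methylpent-4-en-1-yl)cyclohex-2-en-1-one, via trimethylsilyl enol ether 7 (not isolated)
Conditions: TMSOTf, Et3N, CH2Cl2, 0 °C; crude 7, then Pd(OAc)2 (1.05 equiv), MeCN, rt
Reagents that add atoms: none
Why: Only the methyl-bearing α-carbon has a hydrogen, so one silyl enol ether forms, and Saegusa–Ito oxidation should give the endocyclic enone, merging both C-6 epimers; the descriptor of the untouched quaternary centre changes to S only through CIP priorities.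

Step 5
Reactants: 8 (6S)-2,6-dimethyl-6-(4-methylpent-4-en-1-yl)cyclohex-2-en-1-one
Product: 10 (6S)-2,6-dimethyl-6-(4-methylpent-4-en-1-yl)cyclohexa-2,4-dien-1-one, via trimethylsilyl dienol ether 9 (not isolated)
Conditions: TMSOTf, Et3N, CH2Cl2, 0 °C; crude 9, then DDQ, CH2Cl2, 0 °C; product kept cold and dark and used at once
Reagents that add atoms: none
Why: With no α'-hydrogen the enone is silylated to the linear dienol ether by γ-deprotonation, and hydride abstraction by DDQ at the remaining allylic CH2 (the dienol ether to dienone dehydrogenation known from steroid 3,5-dienol ethers) gives the 2,4-dienone, which cannot aromatise because C-6 is quaternary.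

Step 6
Reactants: 10 (6S)-2,6-dimethyl-6-(4-methylpent-4-en-1-yl)cyclohexa-2,4-dien-1-one
Product: 12 (4aR,8aS)-2,5,5,8a-tetramethyl-4a,5,6,7,8,8a-hexahydronaphthalen-1(4H)-one, via deconjugated enone 11 (not isolated)
Conditions: Fe(acac)3 (30 mol%), PhSiH3 (2.5 equiv), EtOH/(CH2OH)2 5:1, 30 °C, dilute; then DBU (20 mol%), rt
Reagents that add atoms: none
Why: Proposed new method: an iron hydride formed from Fe(acac)3 and PhSiH3 transfers a hydrogen atom to the electron-rich 1,1-disubstituted alkene to give the tertiary C-4' radical, which adds 6-exo-trig to C-5', the δ-terminus of the ring-B' dienone; the oxapentadienyl radical is reduced to the iron dienolate and protonated by ethanol, and DBU then moves the double bond into conjugation. The closest known reaction type is the hydrogen-atom-transfer-initiated reductive coupling of alkenes with enones (radical conjugate addition) and its 1,6-variants with extended acceptors, which has not been shown intramolecularly on a cyclohexa-2,4-dienone. One ring (A') is closed, 6-exo-trig, and C-4' becomes the gem-dimethyl quaternary carbon. The only new stereocentre, C-5', is controlled by C-10': the three-carbon tether can reach C-5' only on the face of ring B' that carries it, so H-5' ends syn to the C-10' methyl group, which is the cis ring fusion required. The step needs chemoselectivity (hydrogen-atom transfer to the isolated alkene and not to the reducible dienone), secured by the polarity match of the metal hydride with the electron-rich alkene, and regioselectivity (C-5' and not C-7' or the carbonyl carbon), secured by ring size, since attack at C-7' would need a bridged eight-membered ring and addition to C=O is slower and reversible. The dienone is used cold and dilute so that its [4+2] dimerisation and its intramolecular Diels–Alder reaction with the side-chain alkene do not compete, and C-8' needs no control because 11 converges on conjugated enone 12.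

Step 7
Reactants: 12 (4aR,8aS)-2,5,5,8a-tetramethyl-4a,5,6,7,8,8a-hexahydronaphthalen-1(4H)-one
Product: 14 (4aR,8aS)-2,5,5,8a-tetramethyl-3,4,4a,5,6,7,8,8a-octahydronaphthalen-1-yl trifluoromethanesulfonate, via lithium enolate 13 (not isolated)
Conditions: L-Selectride, THF, −78 °C; then N-(5-chloropyridin-2-yl)triflimide, −78 to 0 °C
Reagents that add atoms: N-(5-chloropyridin-2-yl)-N-(trifluoromethylsulfonyl)trifluoromethanesulfonamide, O=S(=O)(N(c1ccc(Cl)cn1)S(=O)(=O)C(F)(F)F)C(F)(F)F
Why: The carbonyl is shielded by the quaternary C-8a, so the bulky hydride should add 1,4, and the regiodefined tetrasubstituted enolate is O-sulfonylated (conjugate reduction–enolate triflation); C-2 stays sp2 and the non-enolisable ring-fusion centres are not touched.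

Step 8
Reactants: 15 (+)-sclareolide
Product: 16 (1R,2R,4aS,8aS)-1-(2-hydroxyethyl)-2,5,5,8a-tetramethyldecahydronaphthalen-2-ol
Conditions: LiAlH4, THF, 0 °C to rt
Reagents that add atoms: none
Why: Hydride reduction of the lactone to the diol; no stereocentre is involved.

Step 9
Reactants: 16 (1R,2R,4aS,8aS)-1-(2-hydroxyethyl)-2,5,5,8a-tetramethyldecahydronaphthalen-2-ol
Product: 17 2-[(1R,2R,4aS,8aS)-2-hydroxy-2,5,5,8a-tetramethyldecahydronaphthalen-1-yl]ethyl acetate
Conditions: Ac2O, pyridine, CH2Cl2, 0 °C to rt
Reagents that add atoms: acetic anhydride, CC(=O)OC(C)=O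
Why: Acylation is selective for the primary alcohol because the hindered tertiary alcohol does not react under these conditions; the acetate also prevents ring closure to the cyclic ether in step 10.

Step 10
Reactants: 17 2-[(1R,2R,4aS,8aS)-2-hydroxy-2,5,5,8a-tetramethyldecahydronaphthalen-1-yl]ethyl acetate
Product: 18 2-[(1S,4aS,8aS)-5,5,8a-trimethyl-2-methylidenedecahydronaphthalen-1-yl]ethyl acetate
Conditions: SOCl2, pyridine, CH2Cl2, −78 °C; AgNO3-silica chromatography
Reagents that add atoms: none
Why: E2 elimination of the chlorosulfite of the equatorial tertiary alcohol, for which only hydrogens of the freely rotating methyl group can be anti-periplanar, should give mainly the exocyclic alkene (minor endocyclic isomers removed by chromatography); the three ring stereocentres are untouched.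

Step 11
Reactants: 18 2-[(1S,4aS,8aS)-5,5,8a-trimethyl-2-methylidenedecahydronaphthalen-1-yl]ethyl acetate
Product: 19 2-[(1S,4aS,8aS)-5,5,8a-trimethyl-2-methylidenedecahydronaphthalen-1-yl]ethan-1-ol
Conditions: K2CO3 (cat.), MeOH, rt
Reagents that add atoms: none
Why: Base-catalysed methanolysis (transesterification) of the acetate, harmless to the acid-sensitive exocyclic alkene.

Step 12
Reactants: 19 2-[(1S,4aS,8aS)-5,5,8a-trimethyl-2-methylidenedecahydronaphthalen-1-yl]ethan-1-ol
Product: 20 (1S,4aS,8aS)-1-(2-iodoethyl)-5,5,8a-trimethyl-2-methylidenedecahydronaphthalene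
Conditions: I2, PPh3, imidazole, CH2Cl2, 0 °C
Reagents that add atoms: iodine, II
Why: Appel-type iodination of the primary alcohol under neutral conditions (SN2 at the CH2 group, no stereocentre involved).

Step 13
Reactants: 20 (1S,4aS,8aS)-1-(2-iodoethyl)-5,5,8a-trimethyl-2-methylidenedecahydronaphthalene; 14 (4aR,8aS)-2,5,5,8a-tetramethyl-3,4,4a,5,6,7,8,8a-octahydronaphthalen-1-yl trifluoromethanesulfonate
Product: 22 (4aS,5S,8aS)-1,1,4a-trimethyl-6-methylidene-5-{2-[(4aR,8aS)-2,5,5,8a-tetramethyl-3,4,4a,5,6,7,8,8a-octahydronaphthalen-1-yl]ethyl}decahydronaphthalene, via alkylzinc iodide 21 (not isolated)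
Conditions: Zn dust, LiCl, THF, 40 °C; then 14, Pd(OAc)2 (5 mol%), SPhos (10 mol%), THF/NMP, 50 °C
Reagents that add atoms: none
Why: Zinc insertion into the primary C–I bond and Negishi sp3–sp2 coupling with the alkenyl triflate join the halves and place the tetrasubstituted alkene exactly where the triflate was; no stereocentre is formed and the non-acidic conditions leave the exocyclic alkene in place.

**Compound list**

1 | 2,6-dimethylcyclohexan-1-one (cis/trans mixture) | CC1CCCC(C)C1=O | starting material
2 | lithium 2,6-dimethylcyclohex-1-en-1-olate | CC1CCCC(C)=C1[O-].[Li+] | intermediate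
3 | allyl 2,6-dimethylcyclohex-1-en-1-yl carbonate (racemic) | C=CCOC(=O)OC1=C(C)CCCC1C | intermediate
4 | (2R)-2-allyl-2,6-dimethylcyclohexan-1-one (C-6 epimers) | O=C1C(C)CCC[C@]1(C)CC=C | intermediate
5 | 9-{3-[(1S)-1,3-dimethyl-2-oxocyclohexyl]propyl}-9-borabicyclo[3.3.1]nonane (same spatial arrangement as in 4) | O=C1C(C)CCC[C@]1(C)CCCB1C2CCCC1CCC2 | intermediate
6 | (2R)-2,6-dimethyl-2-(4-methylpent-4-en-1-yl)cyclohexan-1-one (C-6 epimers) | O=C1C(C)CCC[C@]1(C)CCCC(C)=C | intermediate
7 | trimethyl{[(6S)-2,6-dimethyl-6-(4-methylpent-4-en-1-yl)cyclohex-1-en-1-yl]oxy}silane | C[Si](C)(C)OC1=C(C)CCC[C@]1(C)CCCC(C)=C | intermediate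
8 | (6S)-2,6-dimethyl-6-(4-methylpent-4-en-1-yl)cyclohex-2-en-1-one | O=C1C(C)=CCC[C@]1(C)CCCC(C)=C | intermediate
9 | trimethyl{[(6S)-2,6-dimethyl-6-(4-methylpent-4-en-1-yl)cyclohexa-1,3-dien-1-yl]oxy}silane | C[Si](C)(C)OC1=C(C)C=CC[C@]1(C)CCCC(C)=C | intermediate
10 | (6S)-2,6-dimethyl-6-(4-methylpent-4-en-1-yl)cyclohexa-2,4-dien-1-one | O=C1C(C)=CC=C[C@]1(C)CCCC(C)=C | intermediate
11 | (4aR,8aS)-2,5,5,8a-tetramethyl-4a,5,6,7,8,8a-hexahydronaphthalen-1(2H)-one (C-2 epimers, cis-fused) | O=C1C(C)C=C[C@@H]2C(C)(C)CCC[C@]12C | intermediate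
12 | (4aR,8aS)-2,5,5,8a-tetramethyl-4a,5,6,7,8,8a-hexahydronaphthalen-1(4H)-one (cis-fused) | O=C1C(C)=CC[C@@H]2C(C)(C)CCC[C@]12C | intermediate
13 | lithium (4aR,8aS)-2,5,5,8a-tetramethyl-3,4,4a,5,6,7,8,8a-octahydronaphthalen-1-olate | [Li+].[O-]C1=C(C)CC[C@@H]2C(C)(C)CCC[C@]12C | intermediate
14 | (4aR,8aS)-2,5,5,8a-tetramethyl-3,4,4a,5,6,7,8,8a-octahydronaphthalen-1-yl trifluoromethanesulfonate | O=S(=O)(OC1=C(C)CC[C@@H]2C(C)(C)CCC[C@]12C)C(F)(F)F | intermediate
15 | (+)-sclareolide, (3aR,5aS,9aS,9bR)-3a,6,6,9a-tetramethyldecahydronaphtho[2,1-b]furan-2(1H)-one | C[C@@]12CC[C@H]3C(C)(C)CCC[C@]3(C)[C@H]1CC(=O)O2 | starting material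
16 | (1R,2R,4aS,8aS)-1-(2-hydroxyethyl)-2,5,5,8a-tetramethyldecahydronaphthalen-2-ol | C[C@@]1(O)CC[C@H]2C(C)(C)CCC[C@]2(C)[C@H]1CCO | intermediate
17 | 2-[(1R,2R,4aS,8aS)-2-hydroxy-2,5,5,8a-tetramethyldecahydronaphthalen-1-yl]ethyl acetate | C[C@@]1(O)CC[C@H]2C(C)(C)CCC[C@]2(C)[C@H]1CCOC(C)=O | intermediate
18 | 2-[(1S,4aS,8aS)-5,5,8a-trimethyl-2-methylidenedecahydronaphthalen-1-yl]ethyl acetate | C=C1CC[C@H]2C(C)(C)CCC[C@]2(C)[C@H]1CCOC(C)=O | intermediate
19 | 2-[(1S,4aS,8aS)-5,5,8a-trimethyl-2-methylidenedecahydronaphthalen-1-yl]ethan-1-ol | C=C1CC[C@H]2C(C)(C)CCC[C@]2(C)[C@H]1CCO | intermediate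
20 | (1S,4aS,8aS)-1-(2-iodoethyl)-5,5,8a-trimethyl-2-methylidenedecahydronaphthalene | C=C1CC[C@H]2C(C)(C)CCC[C@]2(C)[C@H]1CCI | intermediate
21 | iodo{2-[(1S,4aS,8aS)-5,5,8a-trimethyl-2-methylidenedecahydronaphthalen-1-yl]ethyl}zinc | C=C1CC[C@H]2C(C)(C)CCC[C@]2(C)[C@H]1CC[Zn]I | intermediate
22 | (4aS,5S,8aS)-1,1,4a-trimethyl-6-methylidene-5-{2-[(4aR,8aS)-2,5,5,8a-tetramethyl-3,4,4a,5,6,7,8,8a-octahydronaphthalen-1-yl]ethyl}decahydronaphthalene | C=C1CC[C@H]2C(C)(C)CCC[C@]2(C)[C@H]1CCC1=C(C)CC[C@@H]2C(C)(C)CCC[C@]12C | target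

**Step count and risks**

Total step count: 13. Longest linear sequence: 8 steps (steps 1–7 and 13); the left half (steps 8–12) is convergent.

Steps most likely to fail:

1. Step 6 (Proposed new method). The tertiary radical may be reduced before it cyclises (plain alkene hydrogenation), the metal hydride may reduce the dienone, or the dienone may dimerise by [4+2] cycloaddition before ring closure. The fallback removes the metal hydride and uses classical stannane chain chemistry (Giese-type addition of a tert-alkyl radical from a bromide to the terminus of a dienyl ketone). It sets out from enone 8 and comes back at 12. Markovnikov addition of HBr (1 equiv, CH2Cl2, −40 °C) to the side-chain alkene of 8 should give (6S)-6-(4-bromo-4-methylpentyl)-2,6-dimethylcyclohex-2-en-1-one F1. The second unsaturation is introduced as in step 5, through {[(6S)-6-(4-bromo-4-methylpentyl)-2,6-dimethylcyclohexa-1,3-dien-1-yl]oxy}trimethylsilane F2 (TMSOTf, Et3N) and DDQ, to give (6S)-6-(4-bromo-4-methylpentyl)-2,6-dimethylcyclohexa-2,4-dien-1-one F3. Slow addition of Bu3SnH with Et3B/air in toluene at 0 °C then generates the same C-4' radical by bromine abstraction; 6-exo closure onto C-5', hydrogen transfer from the stannane and DBU treatment should lead through 11 to 12.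

2. Step 13. Oxidative addition and transmetalation at the tetrasubstituted triflate next to a quaternary carbon may be slow, so that β-hydride elimination or protonation of the alkylzinc takes over. The fallback replaces cross-coupling by carbonyl addition and allylic transposition; it sets out from enone 12 and iodide 20 and comes back at 22. Iodine–lithium exchange on 20 (t-BuLi, Et2O/pentane, −78 °C) gives {2-[(1S,4aS,8aS)-5,5,8a-trimethyl-2-methylidenedecahydronaphthalen-1-yl]ethyl}lithium F4. This adds 1,2 to the carbonyl of 12 to give the tertiary allylic alcohol (4aR,8aS)-2,5,5,8a-tetramethyl-1-{2-[(1S,4aS,8aS)-5,5,8a-trimethyl-2-methylidenedecahydronaphthalen-1-yl]ethyl}-1,4,4a,5,6,7,8,8a-octahydronaphthalen-1-ol F5. SOCl2 (pyridine, Et2O, −20 °C) should convert it with allylic transposition into the secondary allylic chloride (4aR,8aS)-3-chloro-2,5,5,8a-tetramethyl-1-{2-[(1S,4aS,8aS)-5,5,8a-trimethyl-2-methylidenedecahydronaphthalen-1-yl]ethyl}-3,4,4a,5,6,7,8,8a-octahydronaphthalene F6, in which the tetrasubstituted alkene is already in place. LiEt3BH (THF, 0 °C) then displaces chloride at the unhindered C-7' to give 22.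

3. Step 7. Hydride may be delivered 1,2 instead of 1,4, or O-sulfonylation of the hindered tetrasubstituted enolate may stay incomplete. The fallback separates reduction from enolate formation; it sets out from 12 and comes back at 14. Hydrogenation of the enone C=C (H2, Pd/C, EtOAc) gives (4aR,8aS)-2,5,5,8a-tetramethyloctahydronaphthalen-1(2H)-one F7 (both C-2 epimers). KHMDS (THF, −78 to 0 °C) removes its only α-hydrogen to give potassium (4aR,8aS)-2,5,5,8a-tetramethyl-3,4,4a,5,6,7,8,8a-octahydronaphthalen-1-olate F8, which is O-sulfonylated with the same triflimide reagent to give 14.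

**Further compounds**

F1 | step 6 | (6S)-6-(4-bromo-4-methylpentyl)-2,6-dimethylcyclohex-2-en-1-one | O=C1C(C)=CCC[C@]1(C)CCCC(C)(C)Br
F2 | step 6 | {[(6S)-6-(4-bromo-4-methylpentyl)-2,6-dimethylcyclohexa-1,3-dien-1-yl]oxy}trimethylsilane | C[Si](C)(C)OC1=C(C)C=CC[C@]1(C)CCCC(C)(C)Br
F3 | step 6 | (6S)-6-(4-bromo-4-methylpentyl)-2,6-dimethylcyclohexa-2,4-dien-1-one | O=C1C(C)=CC=C[C@]1(C)CCCC(C)(C)Br
F4 | step 13 | {2-[(1S,4aS,8aS)-5,5,8a-trimethyl-2-methylidenedecahydronaphthalen-1-yl]ethyl}lithium | C=C1CC[C@H]2C(C)(C)CCC[C@]2(C)[C@H]1CC[Li]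
F5 | step 13 | (4aR,8aS)-2,5,5,8a-tetramethyl-1-{2-[(1S,4aS,8aS)-5,5,8a-trimethyl-2-methylidenedecahydronaphthalen-1-yl]ethyl}-1,4,4a,5,6,7,8,8a-octahydronaphthalen-1-ol (C-1 epimers) | C=C1CC[C@H]2C(C)(C)CCC[C@]2(C)[C@H]1CCC1(O)C(C)=CC[C@@H]2C(C)(C)CCC[C@]12C
F6 | step 13 | (4aR,8aS)-3-chloro-2,5,5,8a-tetramethyl-1-{2-[(1S,4aS,8aS)-5,5,8a-trimethyl-2-methylidenedecahydronaphthalen-1-yl]ethyl}-3,4,4a,5,6,7,8,8a-octahydronaphthalene (C-3 epimers) | C=C1CC[C@H]2C(C)(C)CCC[C@]2(C)[C@H]1CCC1=C(C)C(Cl)C[C@@H]2C(C)(C)CCC[C@]12C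
F7 | step 7 | (4aR,8aS)-2,5,5,8a-tetramethyloctahydronaphthalen-1(2H)-one (C-2 epimers) | O=C1C(C)CC[C@@H]2C(C)(C)CCC[C@]12C
F8 | step 7 | potassium (4aR,8aS)-2,5,5,8a-tetramethyl-3,4,4a,5,6,7,8,8a-octahydronaphthalen-1-olate | [K+].[O-]C1=C(C)CC[C@@H]2C(C)(C)CCC[C@]12C
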